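The route rests on cutting the C2–C3 bond of the pyranone ring C. The key step is a catalyst-controlled rhodium-carbene 1,6 C–H insertion: the diazo carbon of an aryl diazomethyl ketone (the future C3) inserts into a benzylic C–H bond of a 2,4-bis(silyloxy)benzyl aryl ether, closing ring C and setting the C2 stereocentre in one operation. It exploits the fact that C2 carries both the ring oxygen O1 and the electron-rich ring B, so that its C–H bond is the most hydridic one within reach of C3. The precursor is an open 2-benzyloxy-α-diazoacetophenone in which ring B is merely an O-benzyl group on ring A; the side-chain stereocentres derive from (S)-β-methyl-γ-butyrolactone.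

Key step: step 12

Assumption: one enantiomer of Rh2(BSP)4 is taken to induce the (2S) configuration in step 12; it is chosen by a test cyclisation.

Step 1
Reactants: 1 (4S)-4-methyloxolan-2-one
Product: 3 (3S,4S)-4-methyl-3-(3-methylbut-2-en-1-yl)oxolan-2-one, via lithium enolate 2 (not isolated)
Conditions: LiN(i-Pr)2 (1.05 equiv), THF, −78 °C; then prenyl bromide (1.2 equiv), −78 → −30 °C
Reagents that add atoms: prenyl bromide (1-bromo-3-methylbut-2-ene), CC(C)=CCBr
Why: Enolate alkylation of a β-substituted γ-butyrolactone, in which the allylic bromide approaches the enolate face anti to the C4 methyl group, so that the new C3 stereocentre is set trans to it by substrate control.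

Step 2
Reactants: 4 phloroglucinol
Product: 5 1,3,5-tris(methoxymethoxy)benzene
Conditions: MOMCl (3.6 equiv), i-Pr2NEt (4.5 equiv), DMF, 0 °C → rt
Reagents that add atoms: chloromethyl methyl ether (MOMCl), COCCl
Why: Williamson-type O-alkylation of the three phenols with the reactive α-chloro ether gives the acetal-protected ring, whose methoxymethoxy groups later direct two lithiations.

Step 3
Reactants: 5 1,3,5-tris(methoxymethoxy)benzene; 3 (3S,4S)-4-methyl-3-(3-methylbut-2-en-1-yl)oxolan-2-one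
Product: 8 (1RS,2S,3S)-3-methyl-2-(3-methylbut-2-en-1-yl)-1-[2,4,6-tris(methoxymethoxy)phenyl]butane-1,4-diol, via aryllithium 6 (not isolated), via keto alkoxide 7 (not isolated)
Conditions: 5 (1.3 equiv), n-BuLi (1.25 equiv), THF, 0 °C; then 3, −78 → 0 °C; then LiAlH4 (1 equiv), 0 °C → rt; aq. potassium sodium tartrate
Reagents that add atoms: none
Why: Directed ortho-lithiation between two methoxymethoxy groups gives an aryllithium that opens the lactone by acyl substitution to a hindered 2,6-disubstituted aryl ketone, which resists a second addition, and hydride reduction in the same flask gives the diol; the carbinol centre forms as a mixture of epimers and is removed in step 4, and the two side-chain stereocentres are not touched.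

Step 4
Reactants: 8 (1RS,2S,3S)-3-methyl-2-(3-methylbut-2-en-1-yl)-1-[2,4,6-tris(methoxymethoxy)phenyl]butane-1,4-diol
Product: 9 (2S,3R)-2,6-dimethyl-3-{[2,4,6-tris(methoxymethoxy)phenyl]methyl}hept-5-en-1-ol
Conditions: Et3SiH (5 equiv), CF3CO2H (3 equiv), CH2Cl2, −40 → −20 °C
Reagents that add atoms: none
Why: Ionic hydrogenation (SN1-type): the benzylic alcohol flanked by three alkoxy donors ionises with little acid at low temperature and the cation, formed directly or after reversible capture by the primary hydroxyl as a cyclic ether, is reduced by the silane, while the trisubstituted alkene and the acetals should not be protonated under these conditions.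

Step 5
Reactants: 9 (2S,3R)-2,6-dimethyl-3-{[2,4,6-tris(methoxymethoxy)phenyl]methyl}hept-5-en-1-ol
Product: 11 1-{3-[(2R)-2-[(2S)-1-hydroxypropan-2-yl]-5-methylhex-4-en-1-yl]-2,4,6-tris(methoxymethoxy)phenyl}ethan-1-one, via dilithio species 10 (not isolated)
Conditions: n-BuLi (2.3 equiv), THF, 0 °C; then MeC(O)N(OMe)Me (1.5 equiv), −78 → 0 °C; H2O
Reagents that add atoms: N-methoxy-N-methylacetamide, CC(=O)N(C)OC
Why: Directed ortho-lithiation at one of the two equivalent ring positions flanked by two methoxymethoxy groups (the alkoxide protects the alcohol) and acylation with the N-methoxy-N-methylamide, whose chelated tetrahedral adduct prevents over-addition, should give the methyl ketone as a single regioisomer.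

Step 6
Reactants: 11 1-{3-[(2R)-2-[(2S)-1-hydroxypropan-2-yl]-5-methylhex-4-en-1-yl]-2,4,6-tris(methoxymethoxy)phenyl}ethan-1-one
Product: 12 1-{2,4,6-trihydroxy-3-[(2R)-2-[(2S)-1-hydroxypropan-2-yl]-5-methylhex-4-en-1-yl]phenyl}ethan-1-one
Conditions: HCl (2 M in MeOH), 40 °C
Reagents that add atoms: none
Why: Acid-catalysed acetal methanolysis removes the three methoxymethyl groups, and the trisubstituted alkene should survive because no hydroxyl can reach it through a five- or six-membered ring.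

Step 7
Reactants: 12 1-{2,4,6-trihydroxy-3-[(2R)-2-[(2S)-1-hydroxypropan-2-yl]-5-methylhex-4-en-1-yl]phenyl}ethan-1-one
Product: 13 1-{4,6-bis(tert-butyldimethylsilyloxy)-2-hydroxy-3-[(2R)-2-[(2S)-1-(tert-butyldimethylsilyloxy)propan-2-yl]-5-methylhex-4-en-1-yl]phenyl}ethan-1-one
Conditions: TBSCl (3.1 equiv), imidazole (4 equiv), DMF, −20 → 0 °C
Reagents that add atoms: tert-butyldimethylsilyl chloride (TBSCl), CC(C)(C)[Si](C)(C)Cl
Why: Kinetically controlled silylation should take the primary alcohol, the unchelated 4-hydroxyl and the less hindered 6-hydroxyl, and leave the 2-hydroxyl, which is flanked by the side chain and the acetyl group and locked in a hydrogen bond to the carbonyl oxygen.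

Step 8
Reactants: 14 2,4-dihydroxybenzaldehyde
Product: 15 2,4-bis(tert-butyldimethylsilyloxy)benzaldehyde
Conditions: TBSCl (2.3 equiv), imidazole (3 equiv), DMF, rt
Reagents that add atoms: tert-butyldimethylsilyl chloride (TBSCl), CC(C)(C)[Si](C)(C)Cl
Why: Standard imidazole-promoted silylation of both phenols protects ring B with the same fluoride-labile group as ring A.

Step 9
Reactants: 15 2,4-bis(tert-butyldimethylsilyloxy)benzaldehyde
Product: 16 [2,4-bis(tert-butyldimethylsilyloxy)phenyl]methanol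
Conditions: NaBH4 (1 equiv), THF/MeOH, −10 °C, short reaction time
Reagents that add atoms: none
Why: Borohydride reduction of the aldehyde, run cold and briefly so that the ortho silyl group does not migrate to the new alkoxide.

Step 10
Reactants: 13 1-{4,6-bis(tert-butyldimethylsilyloxy)-2-hydroxy-3-[(2R)-2-[(2S)-1-(tert-butyldimethylsilyloxy)propan-2-yl]-5-methylhex-4-en-1-yl]phenyl}ethan-1-one; 16 [2,4-bis(tert-butyldimethylsilyloxy)phenyl]methanol
Product: 17 1-{2-{[2,4-bis(tert-butyldimethylsilyloxy)phenyl]methoxy}-4,6-bis(tert-butyldimethylsilyloxy)-3-[(2R)-2-[(2S)-1-(tert-butyldimethylsilyloxy)propan-2-yl]-5-methylhex-4-en-1-yl]phenyl}ethan-1-one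
Conditions: PPh3 (1.5 equiv), DIAD (1.5 equiv), toluene, 0 °C → rt
Reagents that add atoms: none
Why: Mitsunobu etherification, in which the acidic chelated phenol displaces the oxyphosphonium derived from the primary benzylic alcohol under neutral conditions that leave the aryl silyl ethers intact.

Step 11
Reactants: 17 1-{2-{[2,4-bis(tert-butyldimethylsilyloxy)phenyl]methoxy}-4,6-bis(tert-butyldimethylsilyloxy)-3-[(2R)-2-[(2S)-1-(tert-butyldimethylsilyloxy)propan-2-yl]-5-methylhex-4-en-1-yl]phenyl}ethan-1-one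
Product: 20 2-diazo-1-{2-{[2,4-bis(tert-butyldimethylsilyloxy)phenyl]methoxy}-4,6-bis(tert-butyldimethylsilyloxy)-3-[(2R)-2-[(2S)-1-(tert-butyldimethylsilyloxy)propan-2-yl]-5-methylhex-4-en-1-yl]phenyl}ethan-1-one, via lithium enolate 18 (not isolated), via trifluoroacetyl ketone 19 (not isolated)
Conditions: LiN(SiMe3)2 (1.1 equiv), THF, −78 °C; CF3CO2CH2CF3 (1.2 equiv); then MsN3 (1.5 equiv), Et3N (1.5 equiv), H2O (1 equiv), MeCN, rt
Reagents that add atoms: methanesulfonyl azide, CS(=O)(=O)N=[N+]=[N-]; 2,2,2-trifluoroethyl trifluoroacetate, O=C(OCC(F)(F)F)C(F)(F)F (its trifluoroacetyl group is carried by 19 and lost again)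
Why: Detrifluoroacetylative diazo transfer (Regitz-type): Claisen condensation of the kinetic enolate with the trifluoroacetate activates the methyl ketone, and diazo transfer from the sulfonyl azide with loss of the trifluoroacetyl group gives the diazomethyl ketone without strongly basic or acidic conditions.

Step 12
Reactants: 20 2-diazo-1-{2-{[2,4-bis(tert-butyldimethylsilyloxy)phenyl]methoxy}-4,6-bis(tert-butyldimethylsilyloxy)-3-[(2R)-2-[(2S)-1-(tert-butyldimethylsilyloxy)propan-2-yl]-5-methylhex-4-en-1-yl]phenyl}ethan-1-one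
Product: 21 (2S)-2-[2,4-bis(tert-butyldimethylsilyloxy)phenyl]-5,7-bis(tert-butyldimethylsilyloxy)-8-[(2R)-2-[(2S)-1-(tert-butyldimethylsilyloxy)propan-2-yl]-5-methylhex-4-en-1-yl]-2,3-dihydro-4H-chromen-4-one
Conditions: Rh2(BSP)4 [dirhodium tetrakis(N-benzenesulfonylprolinate)] (2 mol %) of the handedness required for the (2S) product, CH2Cl2, slow addition of 20 at high dilution, 0 °C → rt
Reagents that add atoms: none
Why: Rh2(BSP)4 extrudes N2 from 20 to give an electrophilic carbene bound to divalent rhodium at the future C3, which inserts into a benzylic C–H bond of the O1–CH2–aryl ether through a concerted, hydride-transfer-like three-centre transition state (rhodium-carbene intramolecular C–H insertion; the closest known reaction type is the formation of chroman-4-ones from 2-alkoxyphenyl diazo ketones under chiral dirhodium carboxylate catalysis). Ring C (O1–C2–C3–C4–C4a–C8a) closes by 1,6 C–H insertion through a six-membered cyclic transition state, the smallest one possible because the 1,5 position is occupied by O1. The new C2 stereocentre is set by the chiral prolinate ligand sphere, which distinguishes the two diastereotopic benzylic hydrogens (catalyst control; the remote side-chain stereocentres are not expected to interfere). The step needs C–H insertion to win over oxonium ylide formation at O1 followed by 1,2-shift of the benzyl group, over reaction at the other ortho oxygen, and over cyclopropanation of the side-chain alkene. This should be secured by the doubly activated C2–H bond (α to oxygen, benzylic, electron-rich ring B), by the bulky and poorly basic silyl ether at O5 that offers no C–H bond within six-membered reach, by the encumbered di-ortho-substituted O1, and by slow addition at high dilution, the alkene being too remote for an intramolecular reaction.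

Step 13
Reactants: 21 (2S)-2-[2,4-bis(tert-butyldimethylsilyloxy)phenyl]-5,7-bis(tert-butyldimethylsilyloxy)-8-[(2R)-2-[(2S)-1-(tert-butyldimethylsilyloxy)propan-2-yl]-5-methylhex-4-en-1-yl]-2,3-dihydro-4H-chromen-4-one
Product: 22 (2S)-2-(2,4-dihydroxyphenyl)-5,7-dihydroxy-8-[(2R)-2-[(2S)-1-hydroxypropan-2-yl]-5-methylhex-4-en-1-yl]-2,3-dihydro-4H-chromen-4-one
Conditions: Bu4NF (8 equiv), AcOH (8 equiv), THF, 0 °C → rt
Reagents that add atoms: none
Why: Fluoride-mediated cleavage of all five silyl ethers under acetic acid buffering, which should avoid the phenoxide-triggered ring opening to the chalcone that would erode the C2 configuration.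

Compound list
1 | (4S)-4-methyloxolan-2-one [(S)-β-methyl-γ-butyrolactone] | O=C1C[C@H](C)CO1 | starting material
2 | lithium enolate of 1 | [Li]OC1=C[C@H](C)CO1 | intermediate (not isolated)
3 | (3S,4S)-4-methyl-3-(3-methylbut-2-en-1-yl)oxolan-2-one (trans) | CC(C)=CC[C@H](C1=O)[C@H](C)CO1 | intermediate
4 | phloroglucinol (benzene-1,3,5-triol) | Oc1cc(O)cc(O)c1 | starting material
5 | 1,3,5-tris(methoxymethoxy)benzene | COCOc1cc(OCOC)cc(OCOC)c1 | intermediate
6 | [2,4,6-tris(methoxymethoxy)phenyl]lithium | [Li]c1c(OCOC)cc(OCOC)cc1OCOC | intermediate (not isolated)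
7 | lithium alkoxide of (2S,3S)-4-hydroxy-3-methyl-2-(3-methylbut-2-en-1-yl)-1-[2,4,6-tris(methoxymethoxy)phenyl]butan-1-one | CC(C)=CC[C@H](C(=O)c1c(OCOC)cc(OCOC)cc1OCOC)[C@H](C)CO[Li] | intermediate (not isolated)
8 | (1RS,2S,3S)-3-methyl-2-(3-methylbut-2-en-1-yl)-1-[2,4,6-tris(methoxymethoxy)phenyl]butane-1,4-diol | CC(C)=CC[C@H](C(O)c1c(OCOC)cc(OCOC)cc1OCOC)[C@H](C)CO | intermediate
9 | (2S,3R)-2,6-dimethyl-3-{[2,4,6-tris(methoxymethoxy)phenyl]methyl}hept-5-en-1-ol | CC(C)=CC[C@H](Cc1c(OCOC)cc(OCOC)cc1OCOC)[C@H](C)CO | intermediate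
10 | dilithio derivative of 9 (lithium alkoxide, aryllithium at the ring carbon between two methoxymethoxy groups) | CC(C)=CC[C@H](Cc1c(OCOC)c([Li])c(OCOC)cc1OCOC)[C@H](C)CO[Li] | intermediate (not isolated)
11 | 1-{3-[(2R)-2-[(2S)-1-hydroxypropan-2-yl]-5-methylhex-4-en-1-yl]-2,4,6-tris(methoxymethoxy)phenyl}ethan-1-one | CC(C)=CC[C@H](Cc1c(OCOC)c(C(C)=O)c(OCOC)cc1OCOC)[C@H](C)CO | intermediate
12 | 1-{2,4,6-trihydroxy-3-[(2R)-2-[(2S)-1-hydroxypropan-2-yl]-5-methylhex-4-en-1-yl]phenyl}ethan-1-one | CC(C)=CC[C@H](Cc1c(O)c(C(C)=O)c(O)cc1O)[C@H](C)CO | intermediate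
13 | 1-{4,6-bis(tert-butyldimethylsilyloxy)-2-hydroxy-3-[(2R)-2-[(2S)-1-(tert-butyldimethylsilyloxy)propan-2-yl]-5-methylhex-4-en-1-yl]phenyl}ethan-1-one | CC(C)=CC[C@H](Cc1c(O)c(C(C)=O)c(O[Si](C)(C)C(C)(C)C)cc1O[Si](C)(C)C(C)(C)C)[C@H](C)CO[Si](C)(C)C(C)(C)C | intermediate
14 | 2,4-dihydroxybenzaldehyde | O=Cc1ccc(O)cc1O | starting material
15 | 2,4-bis(tert-butyldimethylsilyloxy)benzaldehyde | O=Cc1ccc(O[Si](C)(C)C(C)(C)C)cc1O[Si](C)(C)C(C)(C)C | intermediate
16 | [2,4-bis(tert-butyldimethylsilyloxy)phenyl]methanol | OCc1ccc(O[Si](C)(C)C(C)(C)C)cc1O[Si](C)(C)C(C)(C)C | intermediate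
17 | 1-{2-{[2,4-bis(tert-butyldimethylsilyloxy)phenyl]methoxy}-4,6-bis(tert-butyldimethylsilyloxy)-3-[(2R)-2-[(2S)-1-(tert-butyldimethylsilyloxy)propan-2-yl]-5-methylhex-4-en-1-yl]phenyl}ethan-1-one | CC(C)=CC[C@H](Cc1c(OCc2ccc(O[Si](C)(C)C(C)(C)C)cc2O[Si](C)(C)C(C)(C)C)c(C(C)=O)c(O[Si](C)(C)C(C)(C)C)cc1O[Si](C)(C)C(C)(C)C)[C@H](C)CO[Si](C)(C)C(C)(C)C | intermediate
18 | lithium enolate of 17 | CC(C)=CC[C@H](Cc1c(OCc2ccc(O[Si](C)(C)C(C)(C)C)cc2O[Si](C)(C)C(C)(C)C)c(C(=C)O[Li])c(O[Si](C)(C)C(C)(C)C)cc1O[Si](C)(C)C(C)(C)C)[C@H](C)CO[Si](C)(C)C(C)(C)C | intermediate (not isolated)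
19 | trifluoroacetyl derivative of 17 (4,4,4-trifluoro-1-arylbutane-1,3-dione) | CC(C)=CC[C@H](Cc1c(OCc2ccc(O[Si](C)(C)C(C)(C)C)cc2O[Si](C)(C)C(C)(C)C)c(C(=O)CC(=O)C(F)(F)F)c(O[Si](C)(C)C(C)(C)C)cc1O[Si](C)(C)C(C)(C)C)[C@H](C)CO[Si](C)(C)C(C)(C)C | intermediate (not isolated)
20 | 2-diazo-1-{2-{[2,4-bis(tert-butyldimethylsilyloxy)phenyl]methoxy}-4,6-bis(tert-butyldimethylsilyloxy)-3-[(2R)-2-[(2S)-1-(tert-butyldimethylsilyloxy)propan-2-yl]-5-methylhex-4-en-1-yl]phenyl}ethan-1-one | CC(C)=CC[C@H](Cc1c(OCc2ccc(O[Si](C)(C)C(C)(C)C)cc2O[Si](C)(C)C(C)(C)C)c(C(=O)C=[N+]=[N-])c(O[Si](C)(C)C(C)(C)C)cc1O[Si](C)(C)C(C)(C)C)[C@H](C)CO[Si](C)(C)C(C)(C)C | intermediate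
21 | (2S)-2-[2,4-bis(tert-butyldimethylsilyloxy)phenyl]-5,7-bis(tert-butyldimethylsilyloxy)-8-[(2R)-2-[(2S)-1-(tert-butyldimethylsilyloxy)propan-2-yl]-5-methylhex-4-en-1-yl]-2,3-dihydro-4H-chromen-4-one | CC(C)=CC[C@H](Cc1c(O[Si](C)(C)C(C)(C)C)cc(O[Si](C)(C)C(C)(C)C)c2c1O[C@H](c1ccc(O[Si](C)(C)C(C)(C)C)cc1O[Si](C)(C)C(C)(C)C)CC2=O)[C@H](C)CO[Si](C)(C)C(C)(C)C | intermediate
22 | (2S)-2-(2,4-dihydroxyphenyl)-5,7-dihydroxy-8-[(2R)-2-[(2S)-1-hydroxypropan-2-yl]-5-methylhex-4-en-1-yl]-2,3-dihydro-4H-chromen-4-one | CC(C)=CC[C@H](Cc1c(O)cc(O)c2c1O[C@H](c1ccc(O)cc1O)CC2=O)[C@H](C)CO | target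

Total step count: 13
Longest linear sequence: 10 steps (steps 1, 3, 4, 5, 6, 7, 10, 11, 12, 13; the branch from 4 through step 2 is equally long)

Steps most likely to fail

Step 12. The carbene may be intercepted by the lone pair of O1 (oxonium ylide formation followed by 1,2-migration of the electron-rich benzyl group) faster than it inserts into the C–H bond, and diastereoselection by the chiral carboxylate may be incomplete. The fallback sets out from 13 and aldehyde 15 and comes back at 21; it closes ring C at the O1–C2 bond by an organocatalytic oxa-Michael addition. Phenol 13 is acylated through its dianion (LiN(SiMe3)2, 3.2 equiv, THF, −78 °C; Boc2O) to the tert-butyl β-keto ester F1. Knoevenagel condensation with 15 (piperidine, AcOH, toluene, 4 Å molecular sieves) gives the alkylidene β-keto ester F2. A cinchona-derived bifunctional thiourea (10 mol %, toluene, −25 °C; quinine or quinidine series chosen for the 2S sense) then effects the stereoselective conjugate addition of the phenol to give the 3-(tert-butoxycarbonyl)flavanone F3. TsOH (toluene, 80 °C) removes the ester group by loss of 2-methylpropene and CO2 to give 21, which continues with step 13.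

Step 4. Ionisation of the benzylic alcohol may be accompanied by proton loss toward the neighbouring stereocentre (epimerisation next to the cation) or by acid cleavage of the acetal protecting groups before hydride transfer. The fallback sets out from 8 and comes back at 9; it replaces the cation by a radical. The primary hydroxyl of 8 is silylated selectively (TBSCl, imidazole, CH2Cl2, 0 °C) to the mono-silyl ether F4. The benzylic alcohol is converted into the S-methyl xanthate F5 (NaH, CS2, MeI, THF). Barton–McCombie deoxygenation (Bu3SnH, AIBN, toluene, 90 °C) gives the silyl ether F6, and Bu4NF (THF) frees alcohol 9.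

Step 7. The silylation may fail to discriminate between the two hydroxyls ortho to the acetyl group, so that the wrong ortho oxygen is left free. The fallback sets out from 9 and comes back at 13; it differentiates the oxygens before the acetyl group exists. Acid methanolysis of 9 (HCl, MeOH) gives the alkylphloroglucinol F7. Silylation (TBSCl, 3 equiv, imidazole, DMF) of the primary alcohol, the unhindered hydroxyl para to the side chain and one of the two equivalent ortho hydroxyls gives the monophenol F8. Magnesium-mediated formylation (MgCl2, Et3N, paraformaldehyde, MeCN, 70 °C; Casnati–Skattebøl reaction), specific for the position ortho to the free phenol, gives the salicylaldehyde F9. MeMgBr (2.5 equiv, THF) gives the carbinol F10, and MnO2 (CH2Cl2) oxidises it to 13, in which the free hydroxyl necessarily lies between the side chain and the acetyl group.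

Further compounds
F1 | step 12 | tert-butyl 3-{4,6-bis(tert-butyldimethylsilyloxy)-2-hydroxy-3-[(2R)-2-[(2S)-1-(tert-butyldimethylsilyloxy)propan-2-yl]-5-methylhex-4-en-1-yl]phenyl}-3-oxopropanoate | CC(C)=CC[C@H](Cc1c(O)c(C(=O)CC(=O)OC(C)(C)C)c(O[Si](C)(C)C(C)(C)C)cc1O[Si](C)(C)C(C)(C)C)[C@H](C)CO[Si](C)(C)C(C)(C)C
F2 | step 12 | tert-butyl 2-{[2,4-bis(tert-butyldimethylsilyloxy)phenyl]methylidene} derivative of F1 (alkylidene β-keto ester, free 2-hydroxyl) | CC(C)=CC[C@H](Cc1c(O)c(C(=O)C(=Cc2ccc(O[Si](C)(C)C(C)(C)C)cc2O[Si](C)(C)C(C)(C)C)C(=O)OC(C)(C)C)c(O[Si](C)(C)C(C)(C)C)cc1O[Si](C)(C)C(C)(C)C)[C@H](C)CO[Si](C)(C)C(C)(C)C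
F3 | step 12 | tert-butyl (2S)-2-[2,4-bis(tert-butyldimethylsilyloxy)phenyl]-5,7-bis(tert-butyldimethylsilyloxy)-8-[(2R)-2-[(2S)-1-(tert-butyldimethylsilyloxy)propan-2-yl]-5-methylhex-4-en-1-yl]-4-oxo-3,4-dihydro-2H-chromene-3-carboxylate (C3 unassigned) | CC(C)=CC[C@H](Cc1c(O[Si](C)(C)C(C)(C)C)cc(O[Si](C)(C)C(C)(C)C)c2c1O[C@H](c1ccc(O[Si](C)(C)C(C)(C)C)cc1O[Si](C)(C)C(C)(C)C)C(C(=O)OC(C)(C)C)C2=O)[C@H](C)CO[Si](C)(C)C(C)(C)C
F4 | step 4 | (1RS,2S,3S)-4-(tert-butyldimethylsilyloxy)-3-methyl-2-(3-methylbut-2-en-1-yl)-1-[2,4,6-tris(methoxymethoxy)phenyl]butan-1-ol | CC(C)=CC[C@H](C(O)c1c(OCOC)cc(OCOC)cc1OCOC)[C@H](C)CO[Si](C)(C)C(C)(C)C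
F5 | step 4 | O-benzylic S-methyl xanthate of F4 | CC(C)=CC[C@H](C(OC(=S)SC)c1c(OCOC)cc(OCOC)cc1OCOC)[C@H](C)CO[Si](C)(C)C(C)(C)C
F6 | step 4 | tert-butyldimethylsilyl ether of 9 | CC(C)=CC[C@H](Cc1c(OCOC)cc(OCOC)cc1OCOC)[C@H](C)CO[Si](C)(C)C(C)(C)C
F7 | step 7 | 2-[(2R)-2-[(2S)-1-hydroxypropan-2-yl]-5-methylhex-4-en-1-yl]benzene-1,3,5-triol | CC(C)=CC[C@H](Cc1c(O)cc(O)cc1O)[C@H](C)CO
F8 | step 7 | 3,5-bis(tert-butyldimethylsilyloxy)-2-[(2R)-2-[(2S)-1-(tert-butyldimethylsilyloxy)propan-2-yl]-5-methylhex-4-en-1-yl]phenol | CC(C)=CC[C@H](Cc1c(O)cc(O[Si](C)(C)C(C)(C)C)cc1O[Si](C)(C)C(C)(C)C)[C@H](C)CO[Si](C)(C)C(C)(C)C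
F9 | step 7 | 4,6-bis(tert-butyldimethylsilyloxy)-2-hydroxy-3-[(2R)-2-[(2S)-1-(tert-butyldimethylsilyloxy)propan-2-yl]-5-methylhex-4-en-1-yl]benzaldehyde | CC(C)=CC[C@H](Cc1c(O)c(C=O)c(O[Si](C)(C)C(C)(C)C)cc1O[Si](C)(C)C(C)(C)C)[C@H](C)CO[Si](C)(C)C(C)(C)C
F10 | step 7 | 1-{4,6-bis(tert-butyldimethylsilyloxy)-2-hydroxy-3-[(2R)-2-[(2S)-1-(tert-butyldimethylsilyloxy)propan-2-yl]-5-methylhex-4-en-1-yl]phenyl}ethan-1-ol (carbinol epimers) | CC(C)=CC[C@H](Cc1c(O)c(C(C)O)c(O[Si](C)(C)C(C)(C)C)cc1O[Si](C)(C)C(C)(C)C)[C@H](C)CO[Si](C)(C)C(C)(C)C
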